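**Retrosynthetic overview**
1. The linoleate is attached last, by selective acylation of the primary OH of triol 25; the Z-enal comes from the ring ketone by isopropenyl addition and oxidative 1,3-transposition.
2. The side chain is built on the ring fragment: E-selective Wittig (formyl ylide), alpha-selective geranylbarium addition, then oxidation and CBS reduction to set the (R)-carbinol.
3. The tertiary ring carbinol comes from methylenation of a ring ketone, face-selective epoxidation and hydride opening of the oxirane.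
4. The ring CH and the quaternary carbon are set together by a copper-catalysed asymmetric conjugate addition followed by enolate allylation on enone 3.
5. Ring order: there is only one ring, the cyclohexane; it is bought in with ketone 1 and no ring is formed in the route.

Assumption: in step 3 the enantiomer of the chiral carbene ligand is the one that gives the (6R) centre; this is confirmed once by correlation before scale-up.

**Route**

Step 1
Reactants: 1 7-methyl-1,4-dioxaspiro[4.5]decan-8-one (racemic)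
Product: 2 trimethyl[(7-methyl-1,4-dioxaspiro[4.5]dec-7-en-8-yl)oxy]silane
Conditions: Me3SiCl, Et3N, DMF, 90 °C
Reagents that add atoms: chlorotrimethylsilane C[Si](C)(C)Cl
Why: Silyl enol ether formation under equilibrating conditions gives mainly the more substituted (thermodynamic) enol ether, which fixes the regiochemistry of the dehydrogenation that follows.

Step 2
Reactants: 2 trimethyl[(7-methyl-1,4-dioxaspiro[4.5]dec-7-en-8-yl)oxy]silane
Product: 3 7-methyl-1,4-dioxaspiro[4.5]dec-6-en-8-one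
Conditions: Pd(OAc)2 (1.05 equiv), MeCN, rt
Reagents that add atoms: none
Why: Saegusa–Ito oxidation of the silyl enol ether gives the conjugated 2-methyl enone and leaves the ketal untouched; the minor regioisomeric enone is removed by chromatography.

Step 3
Reactants: 3 7-methyl-1,4-dioxaspiro[4.5]dec-6-en-8-one; 4 (3-bromopropoxy)(tert-butyl)diphenylsilane
Product: 7 (6R,7R)-6-[3-(tert-butyldiphenylsilyloxy)propyl]-7-methyl-7-(prop-2-en-1-yl)-1,4-dioxaspiro[4.5]decan-8-one, via Grignard reagent 5 (not isolated), via bromomagnesium enolate 6 (not isolated)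
Conditions: Mg, THF (4 to 5); 3, Cu(OTf)2 (5 mol %), chiral imidazolinium carbene precursor (6 mol %), Et2O, −30 °C; then allyl iodide, DMPU, −30 °C to rt
Reagents that add atoms: allyl iodide C=CCI
Why: Copper-catalysed asymmetric conjugate addition sets the ring CH centre (6R) under ligand control, and the magnesium enolate is then allylated on the face away from the new chain, so the quaternary centre (7R) forms with allyl trans and methyl cis to that chain (tandem conjugate addition/enolate alkylation).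

Step 4
Reactants: 7 (6R,7R)-ketone
Product: 8 tert-butyl{3-[(6R,7R)-7-methyl-8-methylidene-7-(prop-2-en-1-yl)-1,4-dioxaspiro[4.5]decan-6-yl]propoxy}diphenylsilane
Conditions: Ph3PCH3Br, KOtBu, toluene, 90 °C
Reagents that add atoms: methyltriphenylphosphonium bromide C[P+](c1ccccc1)(c1ccccc1)c1ccccc1.[Br-]
Why: Wittig methylenation with excess ylide at elevated temperature converts even this alpha-quaternary ketone into the exocyclic alkene without touching the ketal, the silyl ether or the allyl group.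

Step 5
Reactants: 8 exocyclic alkene
Product: 9 (6R,7R,8S)-spiro-oxirane of 8 (oxirane O on C8 cis to the allyl group)
Conditions: m-CPBA (1.1 equiv), NaHCO3, CH2Cl2, 0 °C
Reagents that add atoms: 3-chloroperoxybenzoic acid OOC(=O)c1cccc(Cl)c1
Why: Prilezhaev epoxidation prefers the electron-richer 1,1-disubstituted alkene over the allyl group and should come from the ring face that carries the allyl group, because the other face is screened by the axial methyl in one chair and by the syn-axial silyloxypropyl chain in the other; this puts the oxirane oxygen cis to allyl (8S).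

Step 6
Reactants: 9 spiro-oxirane
Product: 10 (6R,7R,8S)-6-[3-(tert-butyldiphenylsilyloxy)propyl]-7,8-dimethyl-7-(prop-2-en-1-yl)-1,4-dioxaspiro[4.5]decan-8-ol
Conditions: LiBHEt3, THF, 0 °C to rt
Reagents that add atoms: none
Why: Reductive epoxide opening by SN2 hydride attack at the oxirane CH2 turns that carbon into the methyl group and leaves the tertiary C–O bond, and so the carbinol configuration (8S), unchanged.

Step 7
Reactants: 10 tertiary alcohol
Product: 12 3-[(6R,7R,8S)-6-[3-(tert-butyldiphenylsilyloxy)propyl]-8-hydroxy-7,8-dimethyl-1,4-dioxaspiro[4.5]decan-7-yl]propan-1-ol, via B-alkyl-9-BBN adduct 11 (not isolated)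
Conditions: 9-BBN (2.5 equiv), THF, rt; then NaOH, H2O2, 0 °C
Reagents that add atoms: hydrogen peroxide OO
Why: Anti-Markovnikov hydroboration–oxidation of the only alkene gives the primary alcohol.

Step 8
Reactants: 12 diol
Product: 13 3-[(6R,7R,8S)-6-[3-(tert-butyldiphenylsilyloxy)propyl]-8-hydroxy-7,8-dimethyl-1,4-dioxaspiro[4.5]decan-7-yl]propanal (open form of its six-membered lactol)
Conditions: Dess–Martin periodinane (1.1 equiv), NaHCO3, CH2Cl2, 0 °C
Reagents that add atoms: none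
Why: Dess–Martin oxidation takes the primary alcohol to the aldehyde while the tertiary alcohol cannot be oxidised, and one equivalent at 0 °C avoids over-oxidation of the lactol.

Step 9
Reactants: 13 hydroxy aldehyde
Product: 14 (2E)-5-[(6R,7R,8S)-6-[3-(tert-butyldiphenylsilyloxy)propyl]-8-hydroxy-7,8-dimethyl-1,4-dioxaspiro[4.5]decan-7-yl]-2-methylpent-2-enal
Conditions: Ph3P=C(CH3)CHO, toluene, 90 °C
Reagents that add atoms: 2-(triphenylphosphoranylidene)propanal CC(C=O)=P(c1ccccc1)(c1ccccc1)c1ccccc1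
Why: Wittig olefination with the stabilised formyl ylide is E-selective and builds the trisubstituted side-chain alkene together with the aldehyde needed for the next C–C bond.

Step 10
Reactants: 14 enal; 15 geranyl chloride [(2E)-1-chloro-3,7-dimethylocta-2,6-diene]
Product: 17 (3E,7E)-1-[(6R,7R,8S)-6-[3-(tert-butyldiphenylsilyloxy)propyl]-8-hydroxy-7,8-dimethyl-1,4-dioxaspiro[4.5]decan-7-yl]-4,8,12-trimethyltrideca-3,7,11-trien-5-ol (both C5 epimers), via geranylbarium chloride 16 (not isolated)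
Conditions: active Ba (from BaI2, 2 LiC12H10), THF; 15 (2.2 equiv), −78 °C; then 14, −78 °C; then H2O
Reagents that add atoms: none
Why: Allylbarium reagents add 1,2 to aldehydes through their alpha carbon with retention of the E geometry (Barbier-type allylbarium addition), which gives the linear adduct and not the branched gamma adduct; the new carbinol centre is uncontrolled here and is corrected in steps 11 and 12.

Step 11
Reactants: 17 allylic alcohol (epimer mixture)
Product: 18 (3E,7E)-1-[(6R,7R,8S)-6-[3-(tert-butyldiphenylsilyloxy)propyl]-8-hydroxy-7,8-dimethyl-1,4-dioxaspiro[4.5]decan-7-yl]-4,8,12-trimethyltrideca-3,7,11-trien-5-one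
Conditions: Dess–Martin periodinane, NaHCO3, CH2Cl2, 0 °C
Reagents that add atoms: none
Why: Buffered Dess–Martin oxidation gives the alpha-methyl enone under neutral conditions, so the skipped double bond is not drawn into conjugation.

Step 12
Reactants: 18 enone
Product: 19 (3E,5R,7E)-1-[(6R,7R,8S)-6-[3-(tert-butyldiphenylsilyloxy)propyl]-8-hydroxy-7,8-dimethyl-1,4-dioxaspiro[4.5]decan-7-yl]-4,8,12-trimethyltrideca-3,7,11-trien-5-ol
Conditions: (S)-2-methyl-CBS-oxazaborolidine (20 mol %), catecholborane, toluene, −78 °C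
Reagents that add atoms: none
Why: Corey–Bakshi–Shibata reduction, in which the alpha-methyl alkenyl group acts as the large substituent, so the (S)-catalyst delivers hydride to give the (5R) allylic alcohol.

Step 13
Reactants: 19 (5R)-allylic alcohol
Product: 20 tert-butyldimethylsilyl ether of 19 at the (5R) side-chain oxygen
Conditions: TBSCl, imidazole, DMF, rt
Reagents that add atoms: tert-butyldimethylsilyl chloride CC(C)(C)[Si](C)(C)Cl
Why: Silylation protects the secondary alcohol from the later chromium oxidation, while the hindered tertiary alcohol does not react with TBSCl/imidazole.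

Step 14
Reactants: 20 bis-silyl ether ketal
Product: 21 (2R,3R,4S)-2-[3-(tert-butyldiphenylsilyloxy)propyl]-3-[(3E,5R,7E)-5-(tert-butyldimethylsilyloxy)-4,8,12-trimethyltrideca-3,7,11-trien-1-yl]-4-hydroxy-3,4-dimethylcyclohexan-1-one
Conditions: pyridinium p-toluenesulfonate, acetone/H2O, 55 °C
Reagents that add atoms: water O
Why: Mild acid-catalysed ketal hydrolysis frees the ring ketone; the silyl ethers survive without an alcohol solvent and the hindered alpha CH centre should not epimerise.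

Step 15
Reactants: 21 ketone
Product: 22 (2R,3R,4S)-2-[3-(tert-butyldiphenylsilyloxy)propyl]-3-[(3E,5R,7E)-5-(tert-butyldimethylsilyloxy)-4,8,12-trimethyltrideca-3,7,11-trien-1-yl]-3,4-dimethyl-1-(prop-1-en-2-yl)cyclohexane-1,4-diol (C1 epimers)
Conditions: CH2=C(CH3)MgBr (3 equiv), CeCl3, THF, −78 to 0 °C
Reagents that add atoms: isopropenylmagnesium bromide CC(=C)[Mg]Br
Why: The organocerium reagent adds 1,2 to the hindered, enolisable ketone without deprotonating it (organocerium carbonyl addition); the new carbinol centre becomes sp2 in the next step, so the epimer mixture is used as such.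

Step 16
Reactants: 22 tertiary allylic alcohol
Product: 24 (2Z)-2-[(2S,3R,4S)-2-[3-(tert-butyldiphenylsilyloxy)propyl]-3-[(3E,5R,7E)-5-(tert-butyldimethylsilyloxy)-4,8,12-trimethyltrideca-3,7,11-trien-1-yl]-4-hydroxy-3,4-dimethylcyclohexylidene]propanal, via rearranged primary chlorochromate ester 23 (not isolated)
Conditions: (C5H5NH)[CrO3Cl], 4 Å sieves, CH2Cl2, rt
Reagents that add atoms: pyridinium chlorochromate [O-][Cr](=O)(=O)Cl.c1cc[nH+]cc1
Why: Babler–Dauben oxidative transposition, in which the tertiary allylic chromate ester shifts [3,3] to the primary one and is oxidised to the enal; the methyl group is expected to turn toward the unsubstituted ring CH2 so that the formyl group ends up cis to the substituted ring CH (Z), but the preference is modest and the E isomer is removed by chromatography.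

Step 17
Reactants: 24 bis-silyl enal
Product: 25 (2Z)-2-[(2S,3R,4S)-4-hydroxy-2-(3-hydroxypropyl)-3-[(3E,5R,7E)-5-hydroxy-4,8,12-trimethyltrideca-3,7,11-trien-1-yl]-3,4-dimethylcyclohexylidene]propanal
Conditions: Bu4NF, AcOH, THF, rt
Reagents that add atoms: none
Why: Fluoride-mediated desilylation removes both silyl ethers, and the acetic acid buffer keeps the enal from deconjugating or epimerising at the gamma CH.

Step 18
Reactants: 25 triol; 26 linoleoyl chloride [(9Z,12Z)-octadeca-9,12-dienoyl chloride]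
Product: 27 3-{(1S,2R,3S,6Z)-3-hydroxy-2-[(3E,5R,7E)-5-hydroxy-4,8,12-trimethyltrideca-3,7,11-trien-1-yl]-2,3-dimethyl-6-(1-oxopropan-2-ylidene)cyclohexyl}propyl (9Z,12Z)-octadeca-9,12-dienoate
Conditions: 26 (1.05 equiv), 2,4,6-collidine, CH2Cl2, −78 °C
Reagents that add atoms: none
Why: Chemoselective esterification, since the acid chloride with collidine at −78 °C acylates the primary alcohol much faster than the branched secondary allylic alcohol or the tertiary alcohol.

**Compound list**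

1 | 7-methyl-1,4-dioxaspiro[4.5]decan-8-one (racemic) | CC1CC2(CCC1=O)OCCO2 | starting material
2 | trimethyl[(7-methyl-1,4-dioxaspiro[4.5]dec-7-en-8-yl)oxy]silane | CC1=C(O[Si](C)(C)C)CCC2(C1)OCCO2 | intermediate
3 | 7-methyl-1,4-dioxaspiro[4.5]dec-6-en-8-one | CC1=CC2(CCC1=O)OCCO2 | intermediate
4 | (3-bromopropoxy)(tert-butyl)diphenylsilane | CC(C)(C)[Si](c1ccccc1)(c1ccccc1)OCCCBr | starting material
5 | [3-(tert-butyldiphenylsilyloxy)propyl]magnesium bromide | CC(C)(C)[Si](c1ccccc1)(c1ccccc1)OCCC[Mg]Br | intermediate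
6 | bromomagnesium enolate of (6R)-6-[3-(tert-butyldiphenylsilyloxy)propyl]-7-methyl-1,4-dioxaspiro[4.5]decan-8-one | CC(C)(C)[Si](c1ccccc1)(c1ccccc1)OCCC[C@H]3C4(OCCO4)CCC(O[Mg]Br)=C3C | intermediate
7 | (6R,7R)-6-[3-(tert-butyldiphenylsilyloxy)propyl]-7-methyl-7-(prop-2-en-1-yl)-1,4-dioxaspiro[4.5]decan-8-one | CC(C)(C)[Si](c1ccccc1)(c1ccccc1)OCCC[C@H]3C4(OCCO4)CCC(=O)[C@]3(C)CC=C | intermediate
8 | tert-butyl{3-[(6R,7R)-7-methyl-8-methylidene-7-(prop-2-en-1-yl)-1,4-dioxaspiro[4.5]decan-6-yl]propoxy}diphenylsilane | CC(C)(C)[Si](c1ccccc1)(c1ccccc1)OCCC[C@H]3C4(OCCO4)CCC(=C)[C@]3(C)CC=C | intermediate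
9 | (6R,7R,8S)-spiro-oxirane of 8, oxirane O cis to allyl | CC(C)(C)[Si](c1ccccc1)(c1ccccc1)OCCC[C@H]3C4(OCCO4)CC[C@]5(OC5)[C@]3(C)CC=C | intermediate
10 | (6R,7R,8S)-6-[3-(tert-butyldiphenylsilyloxy)propyl]-7,8-dimethyl-7-(prop-2-en-1-yl)-1,4-dioxaspiro[4.5]decan-8-ol | CC(C)(C)[Si](c1ccccc1)(c1ccccc1)OCCC[C@H]3C4(OCCO4)CC[C@](C)(O)[C@]3(C)CC=C | intermediate
11 | B-alkyl-9-borabicyclo[3.3.1]nonane adduct of 10 (boron on the terminal allyl carbon) | CC(C)(C)[Si](c1ccccc1)(c1ccccc1)OCCC[C@H]3C4(OCCO4)CC[C@](C)(O)[C@]3(C)CCCB5C6CCCC5CCC6 | intermediate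
12 | 3-[(6R,7R,8S)-6-[3-(tert-butyldiphenylsilyloxy)propyl]-8-hydroxy-7,8-dimethyl-1,4-dioxaspiro[4.5]decan-7-yl]propan-1-ol | CC(C)(C)[Si](c1ccccc1)(c1ccccc1)OCCC[C@H]3C4(OCCO4)CC[C@](C)(O)[C@]3(C)CCCO | intermediate
13 | 3-[(6R,7R,8S)-6-[3-(tert-butyldiphenylsilyloxy)propyl]-8-hydroxy-7,8-dimethyl-1,4-dioxaspiro[4.5]decan-7-yl]propanal (open form of its lactol) | CC(C)(C)[Si](c1ccccc1)(c1ccccc1)OCCC[C@H]3C4(OCCO4)CC[C@](C)(O)[C@]3(C)CCC=O | intermediate
14 | (2E)-5-[(6R,7R,8S)-6-[3-(tert-butyldiphenylsilyloxy)propyl]-8-hydroxy-7,8-dimethyl-1,4-dioxaspiro[4.5]decan-7-yl]-2-methylpent-2-enal | CC(C)(C)[Si](c1ccccc1)(c1ccccc1)OCCC[C@H]3C4(OCCO4)CC[C@](C)(O)[C@]3(C)CC/C=C(\C)C=O | intermediate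
15 | geranyl chloride, (2E)-1-chloro-3,7-dimethylocta-2,6-diene | ClC/C=C(\C)CCC=C(C)C | starting material
16 | geranylbarium chloride | Cl[Ba]C/C=C(\C)CCC=C(C)C | intermediate
17 | (3E,7E)-1-[(6R,7R,8S)-6-[3-(tert-butyldiphenylsilyloxy)propyl]-8-hydroxy-7,8-dimethyl-1,4-dioxaspiro[4.5]decan-7-yl]-4,8,12-trimethyltrideca-3,7,11-trien-5-ol (C5 epimers) | CC(C)(C)[Si](c1ccccc1)(c1ccccc1)OCCC[C@H]3C4(OCCO4)CC[C@](C)(O)[C@]3(C)CC/C=C(\C)C(O)C/C=C(\C)CCC=C(C)C | intermediate
18 | (3E,7E)-1-[(6R,7R,8S)-6-[3-(tert-butyldiphenylsilyloxy)propyl]-8-hydroxy-7,8-dimethyl-1,4-dioxaspiro[4.5]decan-7-yl]-4,8,12-trimethyltrideca-3,7,11-trien-5-one | CC(C)(C)[Si](c1ccccc1)(c1ccccc1)OCCC[C@H]3C4(OCCO4)CC[C@](C)(O)[C@]3(C)CC/C=C(\C)C(=O)C/C=C(\C)CCC=C(C)C | intermediate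
19 | (3E,5R,7E)-1-[(6R,7R,8S)-6-[3-(tert-butyldiphenylsilyloxy)propyl]-8-hydroxy-7,8-dimethyl-1,4-dioxaspiro[4.5]decan-7-yl]-4,8,12-trimethyltrideca-3,7,11-trien-5-ol | CC(C)(C)[Si](c1ccccc1)(c1ccccc1)OCCC[C@H]3C4(OCCO4)CC[C@](C)(O)[C@]3(C)CC/C=C(\C)[C@H](O)C/C=C(\C)CCC=C(C)C | intermediate
20 | (6R,7R,8S)-6-[3-(tert-butyldiphenylsilyloxy)propyl]-7-[(3E,5R,7E)-5-(tert-butyldimethylsilyloxy)-4,8,12-trimethyltrideca-3,7,11-trien-1-yl]-7,8-dimethyl-1,4-dioxaspiro[4.5]decan-8-ol | CC(C)(C)[Si](c1ccccc1)(c1ccccc1)OCCC[C@H]3C4(OCCO4)CC[C@](C)(O)[C@]3(C)CC/C=C(\C)[C@H](O[Si](C)(C)C(C)(C)C)C/C=C(\C)CCC=C(C)C | intermediate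
21 | (2R,3R,4S)-2-[3-(tert-butyldiphenylsilyloxy)propyl]-3-[(3E,5R,7E)-5-(tert-butyldimethylsilyloxy)-4,8,12-trimethyltrideca-3,7,11-trien-1-yl]-4-hydroxy-3,4-dimethylcyclohexan-1-one | CC(C)(C)[Si](c1ccccc1)(c1ccccc1)OCCC[C@H]3C(=O)CC[C@](C)(O)[C@]3(C)CC/C=C(\C)[C@H](O[Si](C)(C)C(C)(C)C)C/C=C(\C)CCC=C(C)C | intermediate
22 | (2R,3R,4S)-2-[3-(tert-butyldiphenylsilyloxy)propyl]-3-[(3E,5R,7E)-5-(tert-butyldimethylsilyloxy)-4,8,12-trimethyltrideca-3,7,11-trien-1-yl]-3,4-dimethyl-1-(prop-1-en-2-yl)cyclohexane-1,4-diol (C1 epimers) | CC(C)(C)[Si](c1ccccc1)(c1ccccc1)OCCC[C@H]3C(O)(C(C)=C)CC[C@](C)(O)[C@]3(C)CC/C=C(\C)[C@H](O[Si](C)(C)C(C)(C)C)C/C=C(\C)CCC=C(C)C | intermediate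
23 | primary allylic chlorochromate ester formed from 22 by [3,3] shift (CH2O–Cr cis to the substituted ring CH) | CC(C)(C)[Si](c1ccccc1)(c1ccccc1)OCCC[C@H]3/C(=C(/C)CO[Cr](=O)(=O)Cl)CC[C@](C)(O)[C@]3(C)CC/C=C(\C)[C@H](O[Si](C)(C)C(C)(C)C)C/C=C(\C)CCC=C(C)C | intermediate
24 | (2Z)-2-[(2S,3R,4S)-2-[3-(tert-butyldiphenylsilyloxy)propyl]-3-[(3E,5R,7E)-5-(tert-butyldimethylsilyloxy)-4,8,12-trimethyltrideca-3,7,11-trien-1-yl]-4-hydroxy-3,4-dimethylcyclohexylidene]propanal | CC(C)(C)[Si](c1ccccc1)(c1ccccc1)OCCC[C@H]3/C(=C(/C)C=O)CC[C@](C)(O)[C@]3(C)CC/C=C(\C)[C@H](O[Si](C)(C)C(C)(C)C)C/C=C(\C)CCC=C(C)C | intermediate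
25 | (2Z)-2-[(2S,3R,4S)-4-hydroxy-2-(3-hydroxypropyl)-3-[(3E,5R,7E)-5-hydroxy-4,8,12-trimethyltrideca-3,7,11-trien-1-yl]-3,4-dimethylcyclohexylidene]propanal | OCCC[C@H]1/C(=C(/C)C=O)CC[C@](C)(O)[C@]1(C)CC/C=C(\C)[C@H](O)C/C=C(\C)CCC=C(C)C | intermediate
26 | linoleoyl chloride, (9Z,12Z)-octadeca-9,12-dienoyl chloride | CCCCC/C=C\C/C=C\CCCCCCCC(=O)Cl | starting material
27 | 3-{(1S,2R,3S,6Z)-3-hydroxy-2-[(3E,5R,7E)-5-hydroxy-4,8,12-trimethyltrideca-3,7,11-trien-1-yl]-2,3-dimethyl-6-(1-oxopropan-2-ylidene)cyclohexyl}propyl (9Z,12Z)-octadeca-9,12-dienoate | CCCCC/C=C\C/C=C\CCCCCCCC(=O)OCCC[C@H]1/C(=C(/C)C=O)CC[C@](C)(O)[C@]1(C)CC/C=C(\C)[C@H](O)C/C=C(\C)CCC=C(C)C | target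

**Step count and risks**

Total: 18 steps. Longest linear sequence: 18 steps (1 to 27); 4, 15 and 26 are bought and enter directly.

The three steps most likely to fail:

Step 3, the asymmetric conjugate addition with allylation next to the ketal carbon, may be slow or give low ee. The fallback sets out from 3 and comes back at 7, and secures the absolute configuration by resolution instead of catalysis. Grignard reagent 5 is added with CuBr·SMe2 and Me3SiCl in THF at −78 °C without chiral ligand; MeLi then frees the enolate, and allyl iodide/DMPU gives the trans ketone as a racemate. This racemate is 7 together with its mirror image, the (6S,7S)-ketone F1. Preparative chromatography on a chiral stationary phase (supercritical CO2/MeOH) returns enantiopure 7, and F1 is discarded.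

Step 5, the epoxidation, rests on a conformational argument and may give the oxygen from the wrong face or with low selectivity. The fallback sets out from 7 and comes back at 13, and delivers the oxygen through a tether from the cis side arm, so the carbinol configuration is fixed by the ring fusion. KN(SiMe3)2 then PhNTf2 turns 7 into vinyl triflate F2. MeMgBr with Fe(acac)3 (5 mol %) gives the ring trisubstituted alkene F3. 9-BBN then NaOH/H2O2 reacts only at the allyl group and gives primary alcohol F4. TEMPO with PhI(OAc)2 in MeCN/H2O gives carboxylic acid F5. Iodine with NaHCO3 gives iodolactone F6 by anti addition, with the lactone oxygen on the tertiary carbon cis to the arm. Bu3SnH with AIBN gives the cis-fused lactone F7. iBu2AlH at −78 °C gives the lactol, which is the ring-closed form of 13.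

Step 16, the oxidative transposition, may give a poor Z/E ratio, and the acidic chromium reagent may close the 1,4-related tertiary alcohols to a bridged ether. The fallback sets out from 21 and comes back at 24, and avoids both the allylic chromate and step 15. Peterson olefination of 21 with lithiated 2-(trimethylsilyl)propanenitrile at −78 °C gives the tetrasubstituted unsaturated nitrile; the Z isomer, separated from E by chromatography, is the (Z)-nitrile F8. iBu2AlH at −78 °C with mild acidic work-up then gives enal 24.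

**Further compounds**

F1 | step 3 | (6S,7S)-6-[3-(tert-butyldiphenylsilyloxy)propyl]-7-methyl-7-(prop-2-en-1-yl)-1,4-dioxaspiro[4.5]decan-8-one (enantiomer of 7) | CC(C)(C)[Si](c1ccccc1)(c1ccccc1)OCCC[C@@H]3C4(OCCO4)CCC(=O)[C@@]3(C)CC=C
F2 | step 5 | (6R,7R)-6-[3-(tert-butyldiphenylsilyloxy)propyl]-7-methyl-7-(prop-2-en-1-yl)-1,4-dioxaspiro[4.5]dec-8-en-8-yl trifluoromethanesulfonate | CC(C)(C)[Si](c1ccccc1)(c1ccccc1)OCCC[C@H]3C4(OCCO4)CC=C(OS(=O)(=O)C(F)(F)F)[C@]3(C)CC=C
F3 | step 5 | tert-butyl{3-[(6R,7R)-7,8-dimethyl-7-(prop-2-en-1-yl)-1,4-dioxaspiro[4.5]dec-8-en-6-yl]propoxy}diphenylsilane | CC(C)(C)[Si](c1ccccc1)(c1ccccc1)OCCC[C@H]3C4(OCCO4)CC=C(C)[C@]3(C)CC=C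
F4 | step 5 | 3-[(6R,7R)-6-[3-(tert-butyldiphenylsilyloxy)propyl]-7,8-dimethyl-1,4-dioxaspiro[4.5]dec-8-en-7-yl]propan-1-ol | CC(C)(C)[Si](c1ccccc1)(c1ccccc1)OCCC[C@H]3C4(OCCO4)CC=C(C)[C@]3(C)CCCO
F5 | step 5 | 3-[(6R,7R)-6-[3-(tert-butyldiphenylsilyloxy)propyl]-7,8-dimethyl-1,4-dioxaspiro[4.5]dec-8-en-7-yl]propanoic acid | CC(C)(C)[Si](c1ccccc1)(c1ccccc1)OCCC[C@H]3C4(OCCO4)CC=C(C)[C@]3(C)CCC(=O)O
F6 | step 5 | cis-fused iodo-delta-lactone from F5 (lactone O on the methyl-bearing ring carbon cis to the arm; iodine on the next ring carbon trans to that O) | CC(C)(C)[Si](c1ccccc1)(c1ccccc1)OCCC[C@H]3C4(OCCO4)C[C@@H](I)[C@](C)(OC(=O)C5)[C@]3(C)C5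
F7 | step 5 | cis-fused delta-lactone, F6 with hydrogen in place of iodine | CC(C)(C)[Si](c1ccccc1)(c1ccccc1)OCCC[C@H]3C4(OCCO4)CC[C@](C)(OC(=O)C5)[C@]3(C)C5
F8 | step 16 | (2Z)-2-[(2S,3R,4S)-2-[3-(tert-butyldiphenylsilyloxy)propyl]-3-[(3E,5R,7E)-5-(tert-butyldimethylsilyloxy)-4,8,12-trimethyltrideca-3,7,11-trien-1-yl]-4-hydroxy-3,4-dimethylcyclohexylidene]propanenitrile | CC(C)(C)[Si](c1ccccc1)(c1ccccc1)OCCC[C@H]3/C(=C(/C)C#N)CC[C@](C)(O)[C@]3(C)CC/C=C(\C)[C@H](O[Si](C)(C)C(C)(C)C)C/C=C(\C)CCC=C(C)C
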